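Ring B of the target carries oxygen at C6 and C9 (para) and methyls at C8 and C10, so it is a masked 2,6-dimethyl-1,4-benzoquinone. Ring A (C1–C2–C3–C4–C5–C10) is then one hydrogenation away from a Diels–Alder cyclohexene. A catalytic enantioselective Diels–Alder reaction of the quinone with 4-methylpenta-1,3-diene forms C1–C10 and C4–C5 in one operation, creates the C10 quaternary centre and delivers all fourteen decalin carbons from two commercial compounds. Reduction and equilibration give the trans-dione. The C9 carbonyl becomes the 9α-oxygenated side chain through a spiro-epoxide, and a palladium-catalysed oxycarbonylation closes the tetrahydrofuran and the lactone together.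

Key step: step 1

Remark: positions are given in labdane numbering (decalin C1–C10, side chain C11–C16, C17 on C8, C18 and C19 on C4, C20 on C10); α is the face opposite the C10 methyl.

Assumption: the (R)-configured oxazaborolidinium catalyst is taken to deliver adduct 3 with the (8aS) quaternary centre; should its facial sense prove opposite, the (S)-catalyst is used and no structure below changes.

Step 1
Reactants: 1 2,6-dimethyl-1,4-benzoquinone; 2 4-methylpenta-1,3-diene
Product: 3 (4aR,8aS)-2,5,5,8a-tetramethyl-4a,5,8,8a-tetrahydronaphthalene-1,4-dione (cis-fused adduct)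
Conditions: 2 (3 equiv), (R)-3,3-diphenyl-1-(2-methylphenyl)tetrahydro-1H,3H-pyrrolo[1,2-c][1,3,2]oxazaborole (20 mol%) activated with Tf2NH (18 mol%), CH2Cl2, −78 → −40 °C
Reagents that add atoms: none
Why: Lewis-acid-accelerated Diels–Alder reaction in which the boron cation binds the more basic, unhindered C6 carbonyl oxygen (lone pair syn to the C5–H), so that the quinone C5=C10 bond becomes an activated enone whose β-carbon is the methyl-bearing C10; the s-cis diene adds suprafacially, its nucleophilic CH2 terminus bonding to C10 and its CMe2 terminus (tertiary allyl-cation character) to C5. The closest known reaction type is the cationic oxazaborolidine-catalysed enantioselective Diels–Alder reaction of quinones. Ring A is closed by a concerted but asynchronous [4+2] cycloaddition. The C10 quaternary centre is fixed by the catalyst, whose aryl groups shield one face of the bound enone, and C5 is formed cis to it by suprafacial addition and is corrected in step 2. The step needs the catalysed regiochemistry (CH2 to C10, CMe2 to C5) and one enantioface; the first is secured by coordination at the carbonyl flanked by two C–H groups and by the polarisation of the diene, the second by the catalyst, while site selectivity is moot because the two quinone C=C bonds are symmetry-equivalent.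

Step 2
Reactants: 3
Product: 5 (2R,4aS,8aS)-2,5,5,8a-tetramethyloctahydronaphthalene-1,4-dione (trans-fused), via cis-fused saturated dione 4 (not isolated)
Conditions: H2 (3 atm), 10% Pd/C, EtOAc, rt; filter and concentrate; then NaOMe (0.2 equiv), MeOH, rt
Reagents that add atoms: none
Why: Catalytic hydrogenation should saturate the ring A alkene and the enedione C7=C8 bond, and methoxide then equilibrates the two enolisable centres C5 and C8 to the thermodynamically preferred trans-fused dione with the C8 methyl equatorial (α).

Step 3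
Reactants: 5
Product: 6 (2R,4R,4aS,8aS)-4-hydroxy-2,5,5,8a-tetramethyloctahydronaphthalen-1(2H)-one (6β-hydroxy-9-ketone)
Conditions: LiBH(s-Bu)3 (L-Selectride, 1.1 equiv), THF, −78 °C; then H2O
Reagents that add atoms: none
Why: Chemoselective hydride reduction in which the bulky borohydride should attack the C6 carbonyl by equatorial approach from the α face (the β face is closed by the syn-axial C10 and C4 methyls) to give the axial 6β-alcohol, while the C9 carbonyl, flanked by the quaternary C10 and the C8 methyl, resists this reagent.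

Step 4
Reactants: 6
Product: 7 (1R,3R,4aS,8aS)-3,4a,8,8-tetramethyl-4-methylidenedecahydronaphthalen-1-ol
Conditions: Ph3PCH3Br (4 equiv), KOt-Bu (4 equiv), toluene, 90 °C
Reagents that add atoms: methyltriphenylphosphonium bromide, C[P+](c1ccccc1)(c1ccccc1)c1ccccc1.[Br-]
Why: Wittig methylenation with excess ylide at elevated temperature is the usual recourse for α,α,α'-trisubstituted cyclohexanones; the 6-alkoxide is inert and the C8 methyl remains equatorial.

Step 5
Reactants: 7
Product: 8 (2R,1'R,3'R,4a'S,8a'S)-3',4a',8',8'-tetramethyloctahydro-1'H-spiro[oxirane-2,4'-naphthalen]-1'-ol (9α,11-epoxide with the oxygen axial on the α face)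
Conditions: mCPBA (1.3 equiv), NaHCO3, CH2Cl2, 0 °C
Reagents that add atoms: mCPBA, OOC(=O)c1cccc(Cl)c1
Why: Prilezhaev epoxidation of the exocyclic alkene should occur from the α face, anti to the adjacent axial C10 methyl, placing the oxygen axial (9α) and C11 equatorial (β).

Step 6
Reactants: 8; 9 2-methylprop-2-en-1-ol
Product: 10 (1R,2R,4R,4aS,8aS)-1-[3-(hydroxymethyl)but-3-en-1-yl]-2,5,5,8a-tetramethyldecahydronaphthalene-1,4-diol
Conditions: 9 (5 equiv), n-BuLi (10 equiv), TMEDA, Et2O–hexane, 0 °C → rt; then 8, THF, 0 °C → rt; then H2O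
Reagents that add atoms: none
Why: The symmetrical allyl dianion formed by allylic lithiation of 9 should open the 1,1-disubstituted epoxide at its CH2 terminus (SN2), forming C11–C12 and leaving the C9–O bond and hence the C9 configuration untouched.

Step 7
Reactants: 10
Product: 11 (5S,6R,8R,9R,10S,13S)-6-hydroxy-9,13-epoxylabdan-16,15-olide
Conditions: PdCl2(MeCN)2 (10 mol%), CuCl2 (3 equiv), NaOAc (3 equiv), CO (1 atm), MeCN, rt
Reagents that add atoms: carbon monoxide, [C-]#[O+]
Why: Intramolecular alkoxycarbonylation catalysed by divalent palladium, in which 5-exo oxypalladation of the 1,1-disubstituted alkene by the tertiary 9-OH, CO insertion into the neopentyl C14–Pd bond (no β-hydrogen) and capture of the acyl-palladium by the C16 hydroxyl should close the tetrahydrofuran and the γ-lactone together; C13 is formed under substrate control, the palladium-bearing C14 being expected on the tetrahydrofuran face flanked by the C8 methine and the hydroxymethyl C16 on the face flanked by the quaternary C10, which is the (13S) arrangement.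

Step 8
Reactants: 11
Product: 12 (5S,6R,8R,9R,10S,13S)-6-acetoxy-9,13-epoxylabdan-16,15-olide
Conditions: Ac2O (3 equiv), DMAP (0.2 equiv), Et3N, CH2Cl2, rt → 40 °C
Reagents that add atoms: acetic anhydride, CC(=O)OC(C)=O
Why: DMAP-catalysed acylation of the only remaining hydroxyl, the hindered axial 6β-OH, should proceed without change of configuration.

Compound list
1 | 2,6-dimethyl-1,4-benzoquinone | CC1=CC(=O)C=C(C)C1=O | starting material
2 | 4-methylpenta-1,3-diene | C=CC=C(C)C | starting material
3 | (4aR,8aS)-2,5,5,8a-tetramethyl-4a,5,8,8a-tetrahydronaphthalene-1,4-dione (cis-fused) | O=C1C=C(C)C(=O)[C@@]2(C)CC=CC(C)(C)[C@@H]12 | intermediate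
4 | (2R,4aR,8aS)-2,5,5,8a-tetramethyloctahydronaphthalene-1,4-dione (cis-fused; either C2 epimer converges in the equilibration) | O=C1C[C@@H](C)C(=O)[C@@]2(C)CCCC(C)(C)[C@@H]12 | intermediate
5 | (2R,4aS,8aS)-2,5,5,8a-tetramethyloctahydronaphthalene-1,4-dione (trans-fused, 8α-methyl) | O=C1C[C@@H](C)C(=O)[C@@]2(C)CCCC(C)(C)[C@H]12 | intermediate
6 | (2R,4R,4aS,8aS)-4-hydroxy-2,5,5,8a-tetramethyloctahydronaphthalen-1(2H)-one | O[C@@H]1C[C@@H](C)C(=O)[C@@]2(C)CCCC(C)(C)[C@H]12 | intermediate
7 | (1R,3R,4aS,8aS)-3,4a,8,8-tetramethyl-4-methylidenedecahydronaphthalen-1-ol | O[C@@H]1C[C@@H](C)C(=C)[C@@]2(C)CCCC(C)(C)[C@H]12 | intermediate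
8 | (2R,1'R,3'R,4a'S,8a'S)-3',4a',8',8'-tetramethyloctahydro-1'H-spiro[oxirane-2,4'-naphthalen]-1'-ol | O[C@@H]1C[C@@H](C)[C@]2(CO2)[C@@]3(C)CCCC(C)(C)[C@H]13 | intermediate
9 | 2-methylprop-2-en-1-ol | CC(=C)CO | starting material
10 | (1R,2R,4R,4aS,8aS)-1-[3-(hydroxymethyl)but-3-en-1-yl]-2,5,5,8a-tetramethyldecahydronaphthalene-1,4-diol | O[C@@H]1C[C@@H](C)[C@](O)(CCC(=C)CO)[C@@]2(C)CCCC(C)(C)[C@H]12 | intermediate
11 | (5S,6R,8R,9R,10S,13S)-6-hydroxy-9,13-epoxylabdan-16,15-olide | O[C@@H]1C[C@@H](C)[C@]2(CC[C@]3(COC(=O)C3)O2)[C@@]2(C)CCCC(C)(C)[C@H]12 | intermediate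
12 | (5S,6R,8R,9R,10S,13S)-6-acetoxy-9,13-epoxylabdan-16,15-olide | CC(=O)O[C@@H]1C[C@@H](C)[C@]2(CC[C@]3(COC(=O)C3)O2)[C@@]2(C)CCCC(C)(C)[C@H]12 | target

Total step count: 8. Longest linear sequence: 8 steps (1 → 12).

Steps most likely to fail

1. Step 1. The (Z)-methyl of the diene disfavours the s-cis conformer, so the cycloaddition may be sluggish and may be overtaken by acid-induced isomerisation or oligomerisation of the diene; a stepwise pathway could also erode enantiofacial control. The fallback sets out from 1 and comes back at 5. The diene is replaced by the strain-activated (prop-2-en-1-ylidene)cyclopropane F1 (from cyclopropyltriphenylphosphonium bromide, NaH and acrolein in THF). Its tied-back terminus no longer obstructs the s-cis conformer, and its exocyclic double bond is released from methylenecyclopropane strain on cycloaddition. With the same catalyst it should give the cis-fused spiro adduct F2, both ring-forming bonds again being made at once. The two C=C bonds are saturated first (H2, PtO2, EtOAc) to the saturated spiro-dione F3, because a vinylcyclopropane would open toward an ethyl group. The distal CH2–CH2 bond of the cyclopropane is then hydrogenolysed (H2, PtO2, AcOH) to unveil the gem-dimethyl group of 4, which is equilibrated to 5 as in step 2.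

2. Step 7. Facial discrimination at C13 during oxypalladation may be poor, because the two faces of the forming tetrahydrofuran differ only by the C8 and C10 flanks; ionisation or acetoxylation of the allylic alcohol may also compete. The fallback sets out from 8 and comes back at 11. Epoxide 8 is opened instead with the dianion of 3-methylbut-3-en-1-ol (n-BuLi, TMEDA) to give the homoallylic triol F4. A hydroxyl-directed, ligand-controlled epoxidation (VO(O-i-Pr)3, chiral bishydroxamic acid ligand, cumene hydroperoxide, toluene) should then deliver the (13R)-13,16-epoxide F5, in which C13 is fixed by the ligand and not by the decalin. Camphorsulfonic acid triggers 5-exo opening by the 9-OH at the tertiary C13 with inversion, giving the spiro-tetrahydrofuran triol F6. TEMPO with PhI(OAc)2 oxidises the unhindered C15 carbinol selectively; the lactol closes onto the neopentyl C16 hydroxyl and is oxidised on to lactone 11.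

3. Step 3. Discrimination between the two hindered carbonyls may be incomplete, with reduction at C9 or over-reduction to the diol. The fallback sets out from 5 and comes back at 7. The C6 carbonyl is masked by kinetic enolisation toward C7 (LiN(i-Pr)2, THF, −78 °C; t-BuMe2SiCl, DMPU) as the silyl enol ether F7. The only remaining carbonyl, C9, is methylenated (Ph3P=CH2, toluene, 90 °C) to the methylidene silyl enol ether F8. Aqueous HCl in THF releases the 9-methylidene-6-ketone F9, and NaBH4 (MeOH, 0 °C) should reduce this single ketone from the α face to 7.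

Further compounds
F1 | step 1 | (prop-2-en-1-ylidene)cyclopropane | C=CC=C1CC1
F2 | step 1 | (4a'R,8a'S)-2',8a'-dimethyl-4a',8a'-dihydro-8'H-spiro[cyclopropane-1,5'-naphthalene]-1',4'-dione (cis-fused) | O=C1C=C(C)C(=O)[C@@]2(C)CC=CC3(CC3)[C@@H]12
F3 | step 1 | (2'R,4a'R,8a'S)-2',8a'-dimethyloctahydro-1'H-spiro[cyclopropane-1,5'-naphthalene]-1',4'-dione (cis-fused) | O=C1C[C@@H](C)C(=O)[C@@]2(C)CCCC3(CC3)[C@@H]12
F4 | step 7 | (1R,2R,4R,4aS,8aS)-1-(5-hydroxy-3-methylidenepentyl)-2,5,5,8a-tetramethyldecahydronaphthalene-1,4-diol | O[C@@H]1C[C@@H](C)[C@](O)(CCC(=C)CCO)[C@@]2(C)CCCC(C)(C)[C@H]12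
F5 | step 7 | (1R,2R,4R,4aS,8aS)-1-{2-[(2R)-2-(2-hydroxyethyl)oxiran-2-yl]ethyl}-2,5,5,8a-tetramethyldecahydronaphthalene-1,4-diol | O[C@@H]1C[C@@H](C)[C@](O)(CC[C@@]3(CCO)CO3)[C@@]2(C)CCCC(C)(C)[C@H]12
F6 | step 7 | (5S,6R,8R,9R,10S,13S)-9,13-epoxylabdane-6,15,16-triol | O[C@@H]1C[C@@H](C)[C@]2(CC[C@@](CO)(CCO)O2)[C@@]2(C)CCCC(C)(C)[C@H]12
F7 | step 3 | (2R,4aS,8aS)-4-[(tert-butyldimethylsilyl)oxy]-2,5,5,8a-tetramethyl-4a,5,6,7,8,8a-hexahydronaphthalen-1(2H)-one | CC(C)(C)[Si](C)(C)OC1=C[C@@H](C)C(=O)[C@@]2(C)CCCC(C)(C)[C@H]12
F8 | step 3 | tert-butyl{[(3R,4aS,8aS)-3,4a,8,8-tetramethyl-4-methylidene-3,4,4a,5,6,7,8,8a-octahydronaphthalen-1-yl]oxy}dimethylsilane | CC(C)(C)[Si](C)(C)OC1=C[C@@H](C)C(=C)[C@@]2(C)CCCC(C)(C)[C@H]12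
F9 | step 3 | (3R,4aS,8aS)-3,4a,8,8-tetramethyl-4-methylideneoctahydronaphthalen-1(2H)-one | O=C1C[C@@H](C)C(=C)[C@@]2(C)CCCC(C)(C)[C@H]12
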